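**Plan**

1. Retrosynthesis (plakortolide locants; ring A = 1,2-dioxane, ring B = γ-lactone): cut C13=C14, then C6–CH3, then both peroxide C–O bonds (O–C3 and O–C6), then C2=C3 and C1–O of ring B, then C4–C5.
2. Forward: the enol silane of dec-9-en-2-one and methyl pyruvate are joined by a copper–bis(oxazoline) Mukaiyama aldol, which sets C4 (S) by catalyst control and brings in the C6 ketone; reduction, oxidation and a ketene ylide then build ring B as a butenolide.
3. Ring A arises in one operation: the C6 ketone takes up H2O2 and MeOH as a hydroperoxy ketal, and its O–O–H adds to C3 of the butenolide.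
4. Feature that allows this: the C6 carbonyl carbon stands 1,4 to C3, the β-carbon of the C1(=O)–C2=C3 acceptor of ring B, across the quaternary C4; the peroxide oxygen reaches C3 only through a six-membered transition state on the C5 face, so ring A closes cis onto ring B and C3 (S) follows from C4.
5. The C6–OMe group (ketone oxidation level, used as helper) is then replaced by CH3 through the cyclic peroxycarbenium ion, which sets C6 (S) under control of the C4–O bond.
6. The acid- and oxidant-sensitive (E,E)-phenyldiene is made last from the terminal alkene (ozonolysis, Horner–Wadsworth–Emmons).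

Key step: step 6

Remark: plakortolide locants are C1 (lactone C=O), C2 (CH2), C3 (CH–O–O), C4 (CH3, O-lactone), C5 (CH2), C6 (CH3, O–O, chain), C7–C16 (side chain); the target is (3S,4S,6S); the bicycle is named as 2,3,7-trioxabicyclo[4.3.0]nonan-8-one, whose positions 1, 4 and 6 are plakortolide C3, C6 and C4; dec-9-en-2-one is taken to be a catalogue compound.

**Route**

Step 1
Reactants: 1 dec-9-en-2-one
Product: 3 2-(trimethylsilyloxy)deca-1,9-diene, via lithium enolate 2 (not isolated)
Conditions: LDA (1.05 equiv), THF, −78 °C; then Me3SiCl, −78 °C → rt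
Reagents that add atoms: chlorotrimethylsilane, C[Si](C)(C)Cl
Why: Kinetic deprotonation of the methyl ketone at the CH3 group and O-silylation of the enolate (kinetic enolate trapping) should give the terminal enol silane; no stereocenter is formed.

Step 2
Reactants: 3 2-(trimethylsilyloxy)deca-1,9-diene; 4 methyl pyruvate
Product: 6 methyl (2S)-2-hydroxy-2-methyl-4-oxododec-11-enoate, via silyl ether 5 (not isolated)
Conditions: Cu(OTf)2 (10 mol%), (S,S)-tBu-box [2,2′-isopropylidenebis((4S)-4-tert-butyl-2-oxazoline)] (11 mol%), THF, −78 °C; then 1 M HCl, rt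
Reagents that add atoms: none
Why: Catalytic enantioselective Mukaiyama aldol addition to a pyruvate ester: the pyruvate chelates the square-planar divalent copper through both carbonyl oxygens, the tert-butyl groups of the ligand shield the re face of the ketone and the enol silane adds to the si face, which should set the tertiary carbinol (the future C4) as S; the acid work-up cleaves the silyl ether.

Step 3
Reactants: 6 methyl (2S)-2-hydroxy-2-methyl-4-oxododec-11-enoate
Product: 7 (2S)-2-methyldodec-11-ene-1,2,4-triol (both C4 epimers)
Conditions: LiAlH4, THF, −20 → 0 °C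
Reagents that add atoms: none
Why: Hydride reduction of the ester and the ketone should give the triol; the secondary carbinol (future C6) forms as both epimers, which is of no consequence because it is reoxidised in step 4, and the quaternary carbinol is not touched.

Step 4
Reactants: 7 (2S)-2-methyldodec-11-ene-1,2,4-triol
Product: 8 (2S)-2-hydroxy-2-methyl-4-oxododec-11-enal
Conditions: (COCl)2, DMSO, CH2Cl2, −78 °C; then Et3N, −78 → −20 °C
Reagents that add atoms: none
Why: Swern oxidation should convert the primary alcohol to the aldehyde and the secondary alcohol to the ketone while the tertiary alcohol cannot be oxidised; the α-carbon of the aldehyde is quaternary, so the stereocenter cannot epimerise.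

Step 5
Reactants: 8 (2S)-2-hydroxy-2-methyl-4-oxododec-11-enal; 9 (triphenylphosphoranylidene)ketene
Product: 11 (5S)-5-methyl-5-(2-oxodec-9-en-1-yl)furan-2(5H)-one, via ester ylide 10 (not isolated)
Conditions: toluene, 90 °C
Reagents that add atoms: none
Why: The tertiary alcohol adds to the ketene ylide to give an ester-stabilised ylide that undergoes intramolecular Wittig olefination with the neighbouring aldehyde (butenolide synthesis from an α-hydroxy carbonyl compound), five-ring closure on the aldehyde being preferred over six-ring closure on the less electrophilic ketone; C4 is not touched.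

Step 6
Reactants: 11 (5S)-5-methyl-5-(2-oxodec-9-en-1-yl)furan-2(5H)-one
Product: 13 (1S,6S)-4-methoxy-6-methyl-4-(oct-7-en-1-yl)-2,3,7-trioxabicyclo[4.3.0]nonan-8-one (both ketal epimers at C6 of the plakortolide skeleton), via hydroperoxy ketal 12 (not isolated)
Conditions: urea–hydrogen peroxide (5 equiv), Sc(OTf)3 (10 mol%), MeOH, rt; solvent exchange; Et2NH (0.5 equiv), CF3CH2OH, rt
Reagents that add atoms: hydrogen peroxide (from its urea adduct), OO; methanol, CO
Why: Sc(OTf)3 activates the C6 ketone for addition of methanol and H2O2 to give the α-methoxy hydroperoxide 12; Et2NH then deprotonates the hydroperoxide, the peroxide anion adds to C3 of the butenolide (oxa-Michael addition) and the lactone enolate is protonated at C2. The closest known reaction type is the formation of a hydroperoxy ketal from a ketone followed by amine-mediated intramolecular conjugate addition of the hydroperoxide to an unsaturated ester or lactone, which gives 3-methoxy-1,2-dioxanes. Ring A closes 6-exo-trig (oxygen onto C3, the C2=C3 bond exocyclic to the new ring). C3 is controlled by C4: the C5–C6–O–O tether is bound to one face of the planar butenolide and can deliver oxygen only to that face, so the ring fusion should be cis and C3 should be S, while C6 forms as both ketal epimers, which converge in step 7. The step needs the hydroperoxide and not a hydroxyl group to attack (a free hemiketal OH would close 5-exo to a tetrahydrofuran), which the methyl ketal secures, and it needs the ketone to be masked before base is present, because the free β-acyloxy ketone could lose the lactone carboxylate by E1cB elimination. Only C3 lies within reach of the peroxide oxygen, so no regiochemical alternative exists.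

Step 7
Reactants: 13 (1S,6S)-4-methoxy-6-methyl-4-(oct-7-en-1-yl)-2,3,7-trioxabicyclo[4.3.0]nonan-8-one
Product: 14 (1S,4S,6S)-4,6-dimethyl-4-(oct-7-en-1-yl)-2,3,7-trioxabicyclo[4.3.0]nonan-8-one
Conditions: AlMe3 (3 equiv), Me3SiOTf (10 mol%), CH2Cl2, −78 → −40 °C; aqueous work-up
Reagents that add atoms: trimethylaluminium, C[Al](C)C
Why: Proposed new method: the silyl triflate (and then the aluminium Lewis acid formed in the reaction) should ionise the exocyclic C6–OMe bond, the more basic of the two ketal oxygens, to the cyclic peroxycarbenium ion, and AlMe3 should transfer CH3 to C6 faster than it attacks the O–O bond at low temperature; the closest known reaction types are the Lewis acid-mediated substitution of alkoxy-1,2-dioxanes and alkoxy-1,2-dioxolanes by allylsilanes and enol silanes through peroxycarbenium ions and the AlMe3 methylation of cyclic ketals through oxocarbenium ions; both chair-like axial attacks on the half-chair cation meet a syn-axial group on C4, and attack cis to the smaller C4–O bond (not cis to the C4 methyl group) is expected, which places the new methyl cis to the lactone oxygen and leaves the chain equatorial, so that C6 should be S from either ketal epimer.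

Step 8
Reactants: 14 (1S,4S,6S)-4,6-dimethyl-4-(oct-7-en-1-yl)-2,3,7-trioxabicyclo[4.3.0]nonan-8-one
Product: 16 7-[(1S,4S,6S)-4,6-dimethyl-8-oxo-2,3,7-trioxabicyclo[4.3.0]nonan-4-yl]heptanal, via ozonide 15 (not isolated)
Conditions: O3, CH2Cl2, −78 °C; then Me2S, −78 °C → rt
Reagents that add atoms: ozone, [O-][O+]=O
Why: Ozonolysis with reductive work-up should cleave the only C=C bond to the aldehyde; dialkyl peroxides and the lactone are inert to ozone and to dimethyl sulfide, and no stereocenter is involved.

Step 9
Reactants: 16 7-[(1S,4S,6S)-4,6-dimethyl-8-oxo-2,3,7-trioxabicyclo[4.3.0]nonan-4-yl]heptanal; 17 diethyl [(2E)-3-phenylprop-2-en-1-yl]phosphonate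
Product: 19 plakortolide R, via lithiated phosphonate 18 (not isolated)
Conditions: 17, LiN(SiMe3)2 (1.05 equiv), THF, −78 °C; then 16, −78 → 0 °C
Reagents that add atoms: none
Why: Horner–Wadsworth–Emmons olefination with the allylic phosphonate anion should form the C13=C14 bond with E geometry and keep the E styryl bond; the preformed anion should be consumed by the aldehyde at low temperature faster than it deprotonates C2 of the lactone, so the three stereocenters are not touched.

**Compound list**

1 | dec-9-en-2-one | CC(=O)CCCCCCC=C | starting material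
2 | lithium enolate of 1 (not isolated) | [Li+].[O-]C(=C)CCCCCCC=C | intermediate
3 | 2-(trimethylsilyloxy)deca-1,9-diene | C=C(O[Si](C)(C)C)CCCCCCC=C | intermediate
4 | methyl pyruvate | CC(=O)C(=O)OC | starting material
5 | methyl (2S)-2-methyl-4-oxo-2-(trimethylsilyloxy)dodec-11-enoate (not isolated) | COC(=O)[C@@](C)(O[Si](C)(C)C)CC(=O)CCCCCCC=C | intermediate
6 | methyl (2S)-2-hydroxy-2-methyl-4-oxododec-11-enoate | COC(=O)[C@@](C)(O)CC(=O)CCCCCCC=C | intermediate
7 | (2S)-2-methyldodec-11-ene-1,2,4-triol (both C4 epimers) | OC[C@@](C)(O)CC(O)CCCCCCC=C | intermediate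
8 | (2S)-2-hydroxy-2-methyl-4-oxododec-11-enal | O=C[C@@](C)(O)CC(=O)CCCCCCC=C | intermediate
9 | (triphenylphosphoranylidene)ketene | O=C=C=P(c1ccccc1)(c1ccccc1)c1ccccc1 | starting material
10 | (2S)-2-methyl-1,4-dioxododec-11-en-2-yl (triphenylphosphoranylidene)acetate (not isolated) | O=C[C@@](C)(OC(=O)C=P(c1ccccc1)(c1ccccc1)c1ccccc1)CC(=O)CCCCCCC=C | intermediate
11 | (5S)-5-methyl-5-(2-oxodec-9-en-1-yl)furan-2(5H)-one | C=CCCCCCCC(=O)C[C@]1(C)OC(=O)C=C1 | intermediate
12 | (5S)-5-(2-hydroperoxy-2-methoxydec-9-en-1-yl)-5-methylfuran-2(5H)-one (both ketal epimers, not isolated) | C=CCCCCCCC(OC)(OO)C[C@]1(C)OC(=O)C=C1 | intermediate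
13 | (1S,6S)-4-methoxy-6-methyl-4-(oct-7-en-1-yl)-2,3,7-trioxabicyclo[4.3.0]nonan-8-one (both epimers at the ketal carbon) | COC1(CCCCCCC=C)C[C@]2(C)OC(=O)C[C@@H]2OO1 | intermediate
14 | (1S,4S,6S)-4,6-dimethyl-4-(oct-7-en-1-yl)-2,3,7-trioxabicyclo[4.3.0]nonan-8-one | C[C@]1(CCCCCCC=C)C[C@]2(C)OC(=O)C[C@@H]2OO1 | intermediate
15 | (1S,4S,6S)-4,6-dimethyl-4-[6-(1,2,4-trioxolan-3-yl)hexyl]-2,3,7-trioxabicyclo[4.3.0]nonan-8-one (not isolated) | C[C@]1(CCCCCCC3OCOO3)C[C@]2(C)OC(=O)C[C@@H]2OO1 | intermediate
16 | 7-[(1S,4S,6S)-4,6-dimethyl-8-oxo-2,3,7-trioxabicyclo[4.3.0]nonan-4-yl]heptanal | C[C@]1(CCCCCCC=O)C[C@]2(C)OC(=O)C[C@@H]2OO1 | intermediate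
17 | diethyl [(2E)-3-phenylprop-2-en-1-yl]phosphonate | CCOP(=O)(OCC)C/C=C/c1ccccc1 | starting material
18 | lithium salt of 17, deprotonated at the P–CH2 carbon (not isolated) | [Li+].CCOP(=O)(OCC)[CH-]/C=C/c1ccccc1 | intermediate
19 | plakortolide R, (1S,4S,6S)-4,6-dimethyl-4-[(7E,9E)-10-phenyldeca-7,9-dien-1-yl]-2,3,7-trioxabicyclo[4.3.0]nonan-8-one | C[C@]1(CCCCCC/C=C/C=C/c2ccccc2)C[C@]2(C)OC(=O)C[C@@H]2OO1 | target

**Count and risks**

Total step count: 9. Longest linear sequence: 9 steps (1 → 19).

Steps most likely to fail:

Step 7 (labelled step). The organoaluminium may attack the O–O bond, the peroxycarbenium ion may fragment (Hock-type cleavage) or lose a proton to a cyclic peroxy enol ether, or the facial selectivity at C6 may be poor. The fallback uses known chemistry and sets out from 11. Takai–Lombardo methylenation of the ketone (Zn, CH2Br2, TiCl4, THF) should give (5S)-5-methyl-5-(2-methylidenedec-9-en-1-yl)furan-2(5H)-one F1. Isayama–Mukaiyama peroxidation (Co(thd)2 cat., O2, Et3SiH, ClCH2CH2Cl) of the more reactive 1,1-disubstituted alkene should give the tertiary triethylsilyl peroxide (5S)-5-methyl-5-[2-methyl-2-(triethylsilylperoxy)dec-9-en-1-yl]furan-2(5H)-one F2 as both C6 epimers. Bu4NF buffered with AcOH should free the peroxide anion, which closes onto C3 of the butenolide. This is expected to give 14 together with its C6 epimer, (1S,4R,6S)-4,6-dimethyl-4-(oct-7-en-1-yl)-2,3,7-trioxabicyclo[4.3.0]nonan-8-one F3, to be separated by chromatography. The fallback comes back to the route at 14, at the price of no control at C6.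

Step 6. Perhydrolysis of the ketone may stay incomplete, the hydroperoxy ketal may revert to the ketone once the amine is added, the lactone carboxylate may be lost by β-elimination, or the product may suffer Kornblum–DeLaMare cleavage at C3–H. The fallback sets out from 11 and makes the C6–O bond from a tertiary cation instead of from the ketone. MeTi(OiPr)3 should add chemoselectively to the ketone to give the tertiary alcohol (5S)-5-(2-hydroxy-2-methyldec-9-en-1-yl)-5-methylfuran-2(5H)-one F4 (both C6 epimers). Aqueous H2O2 (50%) with catalytic H2SO4 at 0 °C should convert it to the tertiary hydroperoxide (5S)-5-(2-hydroperoxy-2-methyldec-9-en-1-yl)-5-methylfuran-2(5H)-one F5. Et2NH in CF3CH2OH should then close ring A to 14, again accompanied by the C6 epimer F3. The fallback comes back to the route at 14 and bypasses 13 and step 7.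

Step 9. The phosphonate anion may deprotonate C2 of the lactone, which opens ring A by β-elimination of the peroxide or triggers Kornblum–DeLaMare cleavage, and the E selectivity of the new double bond may be incomplete. The fallback sets out from 14 and avoids base altogether: olefin cross-metathesis of the terminal alkene with an excess of (E)-buta-1,3-dien-1-ylbenzene (second-generation Hoveyda–Grubbs catalyst, CH2Cl2, 40 °C) should react at the terminal vinyl group of the diene and give 19 directly. It comes back to the route at 19 and makes no new intermediate.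

Further compounds
F1 | step 7 | (5S)-5-methyl-5-(2-methylidenedec-9-en-1-yl)furan-2(5H)-one | C=CCCCCCCC(=C)C[C@]1(C)OC(=O)C=C1
F2 | step 7 | (5S)-5-methyl-5-[2-methyl-2-(triethylsilylperoxy)dec-9-en-1-yl]furan-2(5H)-one (both C6 epimers) | C=CCCCCCCC(C)(OO[Si](CC)(CC)CC)C[C@]1(C)OC(=O)C=C1
F3 | step 7 | (1S,4R,6S)-4,6-dimethyl-4-(oct-7-en-1-yl)-2,3,7-trioxabicyclo[4.3.0]nonan-8-one | C[C@@]1(CCCCCCC=C)C[C@]2(C)OC(=O)C[C@@H]2OO1
F4 | step 6 | (5S)-5-(2-hydroxy-2-methyldec-9-en-1-yl)-5-methylfuran-2(5H)-one (both C6 epimers) | C=CCCCCCCC(C)(O)C[C@]1(C)OC(=O)C=C1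
F5 | step 6 | (5S)-5-(2-hydroperoxy-2-methyldec-9-en-1-yl)-5-methylfuran-2(5H)-one (both C6 epimers) | C=CCCCCCCC(C)(OO)C[C@]1(C)OC(=O)C=C1
F0 | step 9 | none | none
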